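The inner dihydrobenzofuran is cut at C3–C3a: there C3 holds the ring C arene carbon C3a and a one-carbon arm, the pattern left when the aryl carbon of a chroman-4-one shifts from C4 to C3. Photolysis of a 2-aryl-3-diazochroman-4-one in methanol performs this 1,2-shift, contracts the pyranone to the dihydrofuran ring (O1, C2, C3, C3a, C7a) and turns C4 into the exocyclic methyl ester. Methoxide equilibration then sets C3 trans to the C2 aryl. The precursor is a 3-diazoflavanone whose C2 aryl is the complete, protected outer dihydrobenzofuran unit, itself built by the same cycle, with C2 fixed beforehand by rhodium-catalysed asymmetric conjugate addition to a chromone.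

Key step: step 12

Remarks on the chemistry (assumptions and corrections):
- Only three hydroxyl groups need masking around the key step (one phenol, two primary alcohols), so there are three protecting groups to remove at the end, not four.
- The phenol is carried as a benzyl ether (inert to methoxide) and the two alcohols as tert-butyldimethylsilyl ethers.
- Protonation of the ketene-derived ester enol on the face away from the C2 aryl puts the ester cis; trans is therefore reached by equilibrating the α-aryl ester, which is built into steps 5 and 12.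
- C2 of the diazo ketones and ketenes (8, 9, 22, 23) is labelled S only because C3 outranks the aryl group there; the spatial arrangement is that of the 2R flavanones and of the target.
- The (R) hand of the bisphosphine is assumed to give the 2R flavanone by the usual face model for rhodium/biaryl-bisphosphine conjugate additions; this is to be checked on compound 6 and the antipodal ligand used if the sense proves opposite.

Step 1
Reactants: 1 1-(2-hydroxy-3-methoxyphenyl)ethan-1-one
Product: 2 1-(5-bromo-2-hydroxy-3-methoxyphenyl)ethan-1-one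
Conditions: NBS, MeCN, 0 °C to rt
Reagents that add atoms: N-bromosuccinimide, O=C1CCC(=O)N1Br
Why: Electrophilic aromatic bromination, directed by the phenol to its para position (C5) because both ortho positions are occupied by the acetyl and methoxy groups.

Step 2
Reactants: 2 1-(5-bromo-2-hydroxy-3-methoxyphenyl)ethan-1-one
Product: 4 6-bromo-8-methoxy-4H-chromen-4-one, via enaminone 3 (not isolated)
Conditions: Me2NCH(OMe)2, toluene, 100 °C; then conc. HCl, CH2Cl2, 40 °C
Reagents that add atoms: N,N-dimethylformamide dimethyl acetal, COC(OC)N(C)C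
Why: Enaminone chromone synthesis: the methyl ketone condenses with the formamide acetal, and acid then drives addition of the phenol to the enaminone carbon with loss of dimethylamine.

Step 3
Reactants: 4 6-bromo-8-methoxy-4H-chromen-4-one; 5 [4-(benzyloxy)-3-methoxyphenyl]boronic acid
Product: 6 (2R)-2-[4-(benzyloxy)-3-methoxyphenyl]-6-bromo-8-methoxychroman-4-one
Conditions: [RhCl(C2H4)2]2 (1.5 mol %), (R)-MeO-F12-BIPHEP (3.3 mol %), KOH (10 mol %), toluene/H2O, 20 °C
Reagents that add atoms: none
Why: Hayashi–Miyaura reaction (rhodium-catalysed asymmetric 1,4-addition of an arylboronic acid to a chromone), in which the aryl on monovalent rhodium adds to C2 on the face chosen by the electron-poor bisphosphine and sets C2 (R), while the low temperature and merely catalytic hydroxide keep the flavanone from ring-opening and the aryl bromide is inert.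

Step 4
Reactants: 6 (2R)-2-[4-(benzyloxy)-3-methoxyphenyl]-6-bromo-8-methoxychroman-4-one
Product: 8 (2S)-2-[4-(benzyloxy)-3-methoxyphenyl]-6-bromo-3-diazo-8-methoxychroman-4-one, via trifluoroacetyl ketone 7 (not isolated)
Conditions: LiN(SiMe3)2, THF, −78 °C; CF3CO2CH2CF3, −78 °C; AcOH; then 4-acetamidobenzenesulfonyl azide, Et3N, H2O (1 equiv), MeCN, rt
Reagents that add atoms: 4-acetamidobenzenesulfonyl azide, CC(=O)Nc1ccc(cc1)S(=O)(=O)N=[N+]=[N-]; 2,2,2-trifluoroethyl trifluoroacetate, O=C(OCC(F)(F)F)C(F)(F)F (its atoms stay only in 7)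
Why: Detrifluoroacetylative Regitz-type diazo transfer: the kinetic lithium enolate is C-acylated at −78 °C, where expulsion of the ring oxygen is slow, and the activated dicarbonyl then takes N2 from the sulfonyl azide with loss of the trifluoroacetyl group, leaving C2 untouched.

Step 5
Reactants: 8 (2S)-2-[4-(benzyloxy)-3-methoxyphenyl]-6-bromo-3-diazo-8-methoxychroman-4-one
Product: 11 methyl (2R,3R)-2-[4-(benzyloxy)-3-methoxyphenyl]-5-bromo-7-methoxy-2,3-dihydro-1-benzofuran-3-carboxylate (trans), via ketene 9 (not isolated), via cis ester 10 (not isolated)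
Conditions: hν (365 nm LED), MeOH/THF 3:1, 0 °C, N2; then NaOMe (0.3 equiv), rt
Reagents that add atoms: methanol, CO
Why: Photochemical Wolff rearrangement with ring contraction, in which the acyl aryl carbon shifts to C3 and methanol traps the ketene; the new C3 centre is then brought to trans by methoxide equilibration of the α-aryl ester, with C2 unaffected and the aryl bromide transparent at 365 nm.

Step 6
Reactants: 11 methyl (2R,3R)-2-[4-(benzyloxy)-3-methoxyphenyl]-5-bromo-7-methoxy-2,3-dihydro-1-benzofuran-3-carboxylate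
Product: 12 [(2R,3S)-2-[4-(benzyloxy)-3-methoxyphenyl]-5-bromo-7-methoxy-2,3-dihydro-1-benzofuran-3-yl]methanol
Conditions: LiAlH4, THF, 0 °C; H2O/NaOH work-up
Reagents that add atoms: none
Why: Hydride reduction of the ester to the primary alcohol, which at 0 °C spares the aryl bromide and the benzyl ether and removes the only epimerisable position (the descriptor at C3 changes to S by priority only).

Step 7
Reactants: 12 [(2R,3S)-2-[4-(benzyloxy)-3-methoxyphenyl]-5-bromo-7-methoxy-2,3-dihydro-1-benzofuran-3-yl]methanol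
Product: 13 {[(2R,3S)-2-[4-(benzyloxy)-3-methoxyphenyl]-5-bromo-7-methoxy-2,3-dihydro-1-benzofuran-3-yl]methoxy}(tert-butyl)dimethylsilane
Conditions: TBSCl, imidazole, CH2Cl2, rt
Reagents that add atoms: tert-butyldimethylsilyl chloride, CC(C)(C)[Si](C)(C)Cl
Why: Standard silylation of an unhindered primary alcohol, needed so that the later enolate and organolithium steps see no free hydroxyl group.

Step 8
Reactants: 13 {[(2R,3S)-2-[4-(benzyloxy)-3-methoxyphenyl]-5-bromo-7-methoxy-2,3-dihydro-1-benzofuran-3-yl]methoxy}(tert-butyl)dimethylsilane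
Product: 16 [(2R,3S)-2-[4-(benzyloxy)-3-methoxyphenyl]-3-{[(tert-butyldimethylsilyl)oxy]methyl}-7-methoxy-2,3-dihydro-1-benzofuran-5-yl]boronic acid, via aryllithium 14 (not isolated), via triisopropoxyborate 15 (not isolated)
Conditions: n-BuLi, THF, −78 °C; B(OiPr)3, −78 °C to 0 °C; 1 M HCl to pH 5, 0 °C
Reagents that add atoms: triisopropyl borate, CC(C)OB(OC(C)C)OC(C)C; water, O; n-butyllithium, [Li]CCCC (lithium stays only in 14 and 15)
Why: Bromine–lithium exchange followed by borylation and hydrolysis, the exchange at −78 °C being far faster than any deprotonation of the benzyl ether or of C2–H, so both stereocentres are kept.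

Step 9
Reactants: 17 (allyloxy)(tert-butyl)dimethylsilane; 4 6-bromo-8-methoxy-4H-chromen-4-one
Product: 19 6-{3-[(tert-butyldimethylsilyl)oxy]propyl}-8-methoxy-4H-chromen-4-one, via alkylborane 18 (not isolated)
Conditions: 17 (1.3 equiv), 9-BBN-H (1.25 equiv), THF, 0 °C to rt; then 4, Pd(dppf)Cl2 (5 mol %), K3PO4 (3 M aq.), DMF, 50 °C
Reagents that add atoms: 9-borabicyclo[3.3.1]nonane, B1C2CCCC1CCC2 (its atoms stay only in 18)
Why: Anti-Markovnikov hydroboration of the allyl ether and B-alkyl Suzuki–Miyaura coupling with the aryl bromide, run with the alkene in excess over B–H so that no hydride reaches the chromone and with phosphate as a base mild enough for the pyranone.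

Step 10
Reactants: 19 6-{3-[(tert-butyldimethylsilyl)oxy]propyl}-8-methoxy-4H-chromen-4-one; 16 [(2R,3S)-2-[4-(benzyloxy)-3-methoxyphenyl]-3-{[(tert-butyldimethylsilyl)oxy]methyl}-7-methoxy-2,3-dihydro-1-benzofuran-5-yl]boronic acid
Product: 20 (2R)-2-[(2R,3S)-2-[4-(benzyloxy)-3-methoxyphenyl]-3-{[(tert-butyldimethylsilyl)oxy]methyl}-7-methoxy-2,3-dihydro-1-benzofuran-5-yl]-6-{3-[(tert-butyldimethylsilyl)oxy]propyl}-8-methoxychroman-4-one
Conditions: 19 (1.3 equiv), [RhCl(C2H4)2]2 (2.5 mol %), (R)-MeO-F12-BIPHEP (5.5 mol %), KOH (10 mol %), toluene/THF/H2O, 20 °C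
Reagents that add atoms: none
Why: Hayashi–Miyaura reaction as in step 3, with the new C2 centre (R) set by the catalyst alone because the chromone is achiral and the stereocentres of the boronic acid lie far from the reacting carbon.

Step 11
Reactants: 20 (2R)-2-[(2R,3S)-2-[4-(benzyloxy)-3-methoxyphenyl]-3-{[(tert-butyldimethylsilyl)oxy]methyl}-7-methoxy-2,3-dihydro-1-benzofuran-5-yl]-6-{3-[(tert-butyldimethylsilyl)oxy]propyl}-8-methoxychroman-4-one
Product: 22 (2S)-2-[(2R,3S)-2-[4-(benzyloxy)-3-methoxyphenyl]-3-{[(tert-butyldimethylsilyl)oxy]methyl}-7-methoxy-2,3-dihydro-1-benzofuran-5-yl]-6-{3-[(tert-butyldimethylsilyl)oxy]propyl}-3-diazo-8-methoxychroman-4-one, via trifluoroacetyl ketone 21 (not isolated)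
Conditions: LiN(SiMe3)2, THF, −78 °C; CF3CO2CH2CF3, −78 °C; AcOH; then 4-acetamidobenzenesulfonyl azide, Et3N, H2O (1 equiv), MeCN, rt
Reagents that add atoms: 4-acetamidobenzenesulfonyl azide, CC(=O)Nc1ccc(cc1)S(=O)(=O)N=[N+]=[N-]; 2,2,2-trifluoroethyl trifluoroacetate, O=C(OCC(F)(F)F)C(F)(F)F (its atoms stay only in 21)
Why: Detrifluoroacetylative Regitz-type diazo transfer as in step 4, the ketone α-CH2 being the only position acidic enough for the amide base, so the silyl ethers, the benzyl ether and the outer unit are untouched.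

Step 12
Reactants: 22 (2S)-2-[(2R,3S)-2-[4-(benzyloxy)-3-methoxyphenyl]-3-{[(tert-butyldimethylsilyl)oxy]methyl}-7-methoxy-2,3-dihydro-1-benzofuran-5-yl]-6-{3-[(tert-butyldimethylsilyl)oxy]propyl}-3-diazo-8-methoxychroman-4-one
Product: 25 methyl (2R,3R)-2-[(2R,3S)-2-[4-(benzyloxy)-3-methoxyphenyl]-3-{[(tert-butyldimethylsilyl)oxy]methyl}-7-methoxy-2,3-dihydro-1-benzofuran-5-yl]-5-{3-[(tert-butyldimethylsilyl)oxy]propyl}-7-methoxy-2,3-dihydro-1-benzofuran-3-carboxylate (trans), via ketene 23 (not isolated), via cis ester 24 (not isolated)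
Conditions: hν (365 nm LED), MeOH/THF 3:1, 0 °C, N2, dilute; then NaOMe (0.3 equiv), rt
Reagents that add atoms: methanol, CO
Why: Excitation of the diazo ketone, held s-Z by the six-membered ring, expels N2 while the ring C aryl carbon shifts from the carbonyl carbon to the diazo carbon, giving ketene 23 with the C3–C3a bond in place; methanol adds to the ketene and the ester enol is protonated at C3. The closest known reaction type is the photochemical Wolff ring contraction of cyclic 2-diazo-1-aryl ketones, such as 2-diazo-1-tetralones to indane-1-carboxylates. The dihydrofuran ring (O1, C2, C3, C3a, C7a) is formed not by cyclisation but by excision of C4 from the pyranone through the 1,2-shift, so no exo or endo closure mode applies. The new stereocentre C3 is set under thermodynamic control: kinetic protonation anti to the C2 substituent should give mainly cis ester 24, and catalytic methoxide equilibrates the α-aryl ester to the trans isomer, while C2 has no acidic hydrogen and keeps its configuration. The selectivity needed is migration of the acyl aryl carbon in preference to carbene chemistry at C2 (1,2-hydride shift to the flavone, O–H insertion); it is secured by the locked s-Z geometry under direct irradiation and by the absence of metal catalysts, and the C2 aryl, lying beyond the carbene carbon, cannot be the migrating group.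

Step 13
Reactants: 25 methyl (2R,3R)-2-[(2R,3S)-2-[4-(benzyloxy)-3-methoxyphenyl]-3-{[(tert-butyldimethylsilyl)oxy]methyl}-7-methoxy-2,3-dihydro-1-benzofuran-5-yl]-5-{3-[(tert-butyldimethylsilyl)oxy]propyl}-7-methoxy-2,3-dihydro-1-benzofuran-3-carboxylate
Product: 26 [(2R,3S)-2-[(2R,3S)-2-[4-(benzyloxy)-3-methoxyphenyl]-3-{[(tert-butyldimethylsilyl)oxy]methyl}-7-methoxy-2,3-dihydro-1-benzofuran-5-yl]-5-{3-[(tert-butyldimethylsilyl)oxy]propyl}-7-methoxy-2,3-dihydro-1-benzofuran-3-yl]methanol
Conditions: LiAlH4, THF, 0 °C; H2O/NaOH work-up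
Reagents that add atoms: none
Why: Hydride reduction of the ester to the inner hydroxymethyl group, to which silyl and benzyl ethers are inert and after which C3 can no longer epimerise.

Step 14
Reactants: 26 [(2R,3S)-2-[(2R,3S)-2-[4-(benzyloxy)-3-methoxyphenyl]-3-{[(tert-butyldimethylsilyl)oxy]methyl}-7-methoxy-2,3-dihydro-1-benzofuran-5-yl]-5-{3-[(tert-butyldimethylsilyl)oxy]propyl}-7-methoxy-2,3-dihydro-1-benzofuran-3-yl]methanol
Product: 27 3-[(2R,3S)-2-[(2R,3S)-2-[4-(benzyloxy)-3-methoxyphenyl]-3-(hydroxymethyl)-7-methoxy-2,3-dihydro-1-benzofuran-5-yl]-3-(hydroxymethyl)-7-methoxy-2,3-dihydro-1-benzofuran-5-yl]propan-1-ol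
Conditions: Bu4NF, THF, 0 °C to rt
Reagents that add atoms: none
Why: Fluoride desilylation of the two primary silyl ethers, run while the phenol is still benzylated so that no phenoxide para to a benzylic ether is exposed to the basic fluoride.

Step 15
Reactants: 27 3-[(2R,3S)-2-[(2R,3S)-2-[4-(benzyloxy)-3-methoxyphenyl]-3-(hydroxymethyl)-7-methoxy-2,3-dihydro-1-benzofuran-5-yl]-3-(hydroxymethyl)-7-methoxy-2,3-dihydro-1-benzofuran-5-yl]propan-1-ol
Product: 28 3-[(2R,3S)-2-[(2R,3S)-2-(4-hydroxy-3-methoxyphenyl)-3-(hydroxymethyl)-7-methoxy-2,3-dihydro-1-benzofuran-5-yl]-3-(hydroxymethyl)-7-methoxy-2,3-dihydro-1-benzofuran-5-yl]propan-1-ol (target)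
Conditions: H2 (1 atm), Pd/C (10 %), EtOAc/EtOH, rt, stopped at full conversion
Reagents that add atoms: none
Why: Catalytic hydrogenolysis of the single aryl benzyl ether, which should cleave much faster at one atmosphere than the cyclic benzylic C2–O bonds of the two dihydrofuran rings.

Compound list
1 | 1-(2-hydroxy-3-methoxyphenyl)ethan-1-one | CC(=O)c1cccc(OC)c1O | starting material
2 | 1-(5-bromo-2-hydroxy-3-methoxyphenyl)ethan-1-one | CC(=O)c1cc(Br)cc(OC)c1O | intermediate
3 | (E)-1-(5-bromo-2-hydroxy-3-methoxyphenyl)-3-(dimethylamino)prop-2-en-1-one | CN(C)/C=C/C(=O)c1cc(Br)cc(OC)c1O | intermediate (not isolated)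
4 | 6-bromo-8-methoxy-4H-chromen-4-one | COc1cc(Br)cc2c(=O)ccoc12 | intermediate
5 | [4-(benzyloxy)-3-methoxyphenyl]boronic acid | COc1cc(B(O)O)ccc1OCc1ccccc1 | starting material
6 | (2R)-2-[4-(benzyloxy)-3-methoxyphenyl]-6-bromo-8-methoxychroman-4-one | COc1cc([C@@H]2Oc3c(OC)cc(Br)cc3C(=O)C2)ccc1OCc1ccccc1 | intermediate
7 | (2R)-2-[4-(benzyloxy)-3-methoxyphenyl]-6-bromo-8-methoxy-3-(trifluoroacetyl)chroman-4-one (C3 epimers and enol form) | COc1cc([C@@H]2Oc3c(OC)cc(Br)cc3C(=O)C2C(=O)C(F)(F)F)ccc1OCc1ccccc1 | intermediate (not isolated)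
8 | (2S)-2-[4-(benzyloxy)-3-methoxyphenyl]-6-bromo-3-diazo-8-methoxychroman-4-one | COc1cc([C@@H]2Oc3c(OC)cc(Br)cc3C(=O)C2=[N+]=[N-])ccc1OCc1ccccc1 | intermediate
9 | [(2S)-2-[4-(benzyloxy)-3-methoxyphenyl]-5-bromo-7-methoxy-1-benzofuran-3(2H)-ylidene]methanone (ketene) | COc1cc([C@@H]2Oc3c(OC)cc(Br)cc3C2=C=O)ccc1OCc1ccccc1 | intermediate (not isolated)
10 | methyl (2R,3S)-2-[4-(benzyloxy)-3-methoxyphenyl]-5-bromo-7-methoxy-2,3-dihydro-1-benzofuran-3-carboxylate (cis) | COc1cc([C@@H]2Oc3c(OC)cc(Br)cc3[C@@H]2C(=O)OC)ccc1OCc1ccccc1 | intermediate (not isolated)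
11 | methyl (2R,3R)-2-[4-(benzyloxy)-3-methoxyphenyl]-5-bromo-7-methoxy-2,3-dihydro-1-benzofuran-3-carboxylate (trans) | COc1cc([C@@H]2Oc3c(OC)cc(Br)cc3[C@H]2C(=O)OC)ccc1OCc1ccccc1 | intermediate
12 | [(2R,3S)-2-[4-(benzyloxy)-3-methoxyphenyl]-5-bromo-7-methoxy-2,3-dihydro-1-benzofuran-3-yl]methanol | COc1cc([C@@H]2Oc3c(OC)cc(Br)cc3[C@H]2CO)ccc1OCc1ccccc1 | intermediate
13 | {[(2R,3S)-2-[4-(benzyloxy)-3-methoxyphenyl]-5-bromo-7-methoxy-2,3-dihydro-1-benzofuran-3-yl]methoxy}(tert-butyl)dimethylsilane | COc1cc([C@@H]2Oc3c(OC)cc(Br)cc3[C@H]2CO[Si](C)(C)C(C)(C)C)ccc1OCc1ccccc1 | intermediate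
14 | 5-lithio analogue of 13 (aryllithium, 2R,3S) | COc1cc([C@@H]2Oc3c(OC)cc([Li])cc3[C@H]2CO[Si](C)(C)C(C)(C)C)ccc1OCc1ccccc1 | intermediate (not isolated)
15 | lithium aryl(triisopropoxy)borate derived from 14 (2R,3S) | COc1cc([C@@H]2Oc3c(OC)cc([B-](OC(C)C)(OC(C)C)OC(C)C)cc3[C@H]2CO[Si](C)(C)C(C)(C)C)ccc1OCc1ccccc1.[Li+] | intermediate (not isolated)
16 | [(2R,3S)-2-[4-(benzyloxy)-3-methoxyphenyl]-3-{[(tert-butyldimethylsilyl)oxy]methyl}-7-methoxy-2,3-dihydro-1-benzofuran-5-yl]boronic acid | COc1cc([C@@H]2Oc3c(OC)cc(B(O)O)cc3[C@H]2CO[Si](C)(C)C(C)(C)C)ccc1OCc1ccccc1 | intermediate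
17 | (allyloxy)(tert-butyl)dimethylsilane | C=CCO[Si](C)(C)C(C)(C)C | starting material
18 | 9-{3-[(tert-butyldimethylsilyl)oxy]propyl}-9-borabicyclo[3.3.1]nonane | CC(C)(C)[Si](C)(C)OCCCB1C2CCCC1CCC2 | intermediate (not isolated)
19 | 6-{3-[(tert-butyldimethylsilyl)oxy]propyl}-8-methoxy-4H-chromen-4-one | COc1cc(CCCO[Si](C)(C)C(C)(C)C)cc2c(=O)ccoc12 | intermediate
20 | inner flavanone: (2R)-chroman-4-one carrying the (2R,3S) outer unit at C2, the silyloxypropyl chain at C6 and OMe at C8 | COc1cc([C@@H]2Oc3c(OC)cc([C@@H]4Oc5c(OC)cc(CCCO[Si](C)(C)C(C)(C)C)cc5C(=O)C4)cc3[C@H]2CO[Si](C)(C)C(C)(C)C)ccc1OCc1ccccc1 | intermediate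
21 | 3-(trifluoroacetyl) derivative of 20 (C3 epimers and enol form) | COc1cc([C@@H]2Oc3c(OC)cc([C@@H]4Oc5c(OC)cc(CCCO[Si](C)(C)C(C)(C)C)cc5C(=O)C4C(=O)C(F)(F)F)cc3[C@H]2CO[Si](C)(C)C(C)(C)C)ccc1OCc1ccccc1 | intermediate (not isolated)
22 | 3-diazoflavanone (2S by priority; geometry of 20), key-step precursor | COc1cc([C@@H]2Oc3c(OC)cc([C@@H]4Oc5c(OC)cc(CCCO[Si](C)(C)C(C)(C)C)cc5C(=O)C4=[N+]=[N-])cc3[C@H]2CO[Si](C)(C)C(C)(C)C)ccc1OCc1ccccc1 | intermediate
23 | inner-unit ketene (benzofuran-3(2H)-ylidene methanone; C2 as in 22) | COc1cc([C@@H]2Oc3c(OC)cc([C@@H]4Oc5c(OC)cc(CCCO[Si](C)(C)C(C)(C)C)cc5C4=C=O)cc3[C@H]2CO[Si](C)(C)C(C)(C)C)ccc1OCc1ccccc1 | intermediate (not isolated)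
24 | inner-unit cis methyl ester (inner 2R,3S; outer 2R,3S) | COc1cc([C@@H]2Oc3c(OC)cc([C@@H]4Oc5c(OC)cc(CCCO[Si](C)(C)C(C)(C)C)cc5[C@@H]4C(=O)OC)cc3[C@H]2CO[Si](C)(C)C(C)(C)C)ccc1OCc1ccccc1 | intermediate (not isolated)
25 | inner-unit trans methyl ester (inner 2R,3R; outer 2R,3S), key-step product | COc1cc([C@@H]2Oc3c(OC)cc([C@@H]4Oc5c(OC)cc(CCCO[Si](C)(C)C(C)(C)C)cc5[C@H]4C(=O)OC)cc3[C@H]2CO[Si](C)(C)C(C)(C)C)ccc1OCc1ccccc1 | intermediate
26 | inner hydroxymethyl compound, bis-silyl ether, benzyl ether (all centres 2R,3S) | COc1cc([C@@H]2Oc3c(OC)cc([C@@H]4Oc5c(OC)cc(CCCO[Si](C)(C)C(C)(C)C)cc5[C@H]4CO)cc3[C@H]2CO[Si](C)(C)C(C)(C)C)ccc1OCc1ccccc1 | intermediate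
27 | O-benzyl triol (target with the phenol benzylated) | COc1cc([C@@H]2Oc3c(OC)cc([C@@H]4Oc5c(OC)cc(CCCO)cc5[C@H]4CO)cc3[C@H]2CO)ccc1OCc1ccccc1 | intermediate
28 | 3-[(2R,3S)-2-[(2R,3S)-2-(4-hydroxy-3-methoxyphenyl)-3-(hydroxymethyl)-7-methoxy-2,3-dihydro-1-benzofuran-5-yl]-3-(hydroxymethyl)-7-methoxy-2,3-dihydro-1-benzofuran-5-yl]propan-1-ol | COc1cc([C@@H]2Oc3c(OC)cc([C@@H]4Oc5c(OC)cc(CCCO)cc5[C@H]4CO)cc3[C@H]2CO)ccc1O | target

Total step count: 15. Longest linear sequence: 14 steps (steps 1 to 8, then 10 to 15; step 9 is a branch from compound 4).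

Steps most likely to fail

Step 12. What may go wrong is escape of a free carbene, giving 1,2-hydride shift from C2 to the flavone or O–H insertion of methanol, or base-induced β-elimination of the ring oxygen during the equilibration. The fallback sets out from flavanone 20 and uses the oxidative ring contraction of flavanones: [hydroxy(tosyloxy)iodo]benzene in trimethyl orthoformate/methanol at rt. The enol ether is iodinated at C3 and the same acyl aryl carbon migrates as iodobenzene leaves, which is known to give the trans methyl ester. The sulfonic acid set free in methanol should also strip both silyl ethers, so the product expected is the desilylated trans methyl ester F1. LiAlH4 in THF at 0 °C then reduces F1 directly, and the fallback comes back to the route at compound 27, skipping the fluoride step. Competing migration of the electron-rich C2 aryl is the known weakness of this alternative.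

Step 11. What may go wrong is β-elimination of the ring oxygen from the lithium enolate (opening to the chalcone phenoxide and loss of the C2 configuration), or incomplete C-acylation next to the bulky C2 substituent. The fallback sets out from compound 20 and avoids any enolate. Acid-side α-nitrosation through the enol (isoamyl nitrite, Me3SiCl, CH2Cl2, −20 °C) gives the 3-hydroxyimino ketone F2. A Forster reaction with chloramine (NaOCl, aqueous NH3, NaOH, THF/H2O, 0 °C) then converts the oxime into the diazo group, and the fallback comes back at compound 22.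

Step 10. What may go wrong is protodeboronation of the valuable boronic acid outrunning carbometalation, weak catalyst control giving the C2 epimer, or hydroxide-induced ring opening of the flavanone. The fallback sets out from compounds 13 and 2 and builds the flavanone by condensation and cyclisation instead of conjugate arylation:
- Bromide 13 is lithiated as in step 8 (aryllithium 14) and formylated with DMF to the outer-unit aldehyde F3.
- Acetophenone 2 is coupled with alkylborane 18 under the conditions of step 9 to give the ring C 2-hydroxyacetophenone F4.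
- Claisen–Schmidt condensation (KOH, EtOH, rt) joins them as the 2′-hydroxychalcone F5.
- 6-endo oxa-Michael cyclisation (NaOAc, EtOH, reflux) gives flavanone 20 together with its C2 epimer F6.

The two are diastereomers, to be separated by chromatography, and F6 can be recycled through F5 with the same base. The fallback comes back at compound 20.

Further compounds
F1 | step 12 | methyl (2R,3R)-2-[(2R,3S)-2-[4-(benzyloxy)-3-methoxyphenyl]-3-(hydroxymethyl)-7-methoxy-2,3-dihydro-1-benzofuran-5-yl]-5-(3-hydroxypropyl)-7-methoxy-2,3-dihydro-1-benzofuran-3-carboxylate | COc1cc([C@@H]2Oc3c(OC)cc([C@@H]4Oc5c(OC)cc(CCCO)cc5[C@H]4C(=O)OC)cc3[C@H]2CO)ccc1OCc1ccccc1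
F2 | step 11 | 3-(hydroxyimino) derivative of flavanone 20 (oxime geometry not defined) | COc1cc([C@@H]2Oc3c(OC)cc([C@@H]4Oc5c(OC)cc(CCCO[Si](C)(C)C(C)(C)C)cc5C(=O)C4=NO)cc3[C@H]2CO[Si](C)(C)C(C)(C)C)ccc1OCc1ccccc1
F3 | step 10 | (2R,3S)-2-[4-(benzyloxy)-3-methoxyphenyl]-3-{[(tert-butyldimethylsilyl)oxy]methyl}-7-methoxy-2,3-dihydro-1-benzofuran-5-carbaldehyde | COc1cc([C@@H]2Oc3c(OC)cc(C=O)cc3[C@H]2CO[Si](C)(C)C(C)(C)C)ccc1OCc1ccccc1
F4 | step 10 | 1-(5-{3-[(tert-butyldimethylsilyl)oxy]propyl}-2-hydroxy-3-methoxyphenyl)ethan-1-one | CC(=O)c1cc(CCCO[Si](C)(C)C(C)(C)C)cc(OC)c1O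
F5 | step 10 | (E)-2′-hydroxychalcone from F3 and F4 | COc1cc([C@@H]2Oc3c(OC)cc(/C=C/C(=O)c4cc(CCCO[Si](C)(C)C(C)(C)C)cc(OC)c4O)cc3[C@H]2CO[Si](C)(C)C(C)(C)C)ccc1OCc1ccccc1
F6 | step 10 | C2 epimer of flavanone 20 (inner 2S) | COc1cc([C@@H]2Oc3c(OC)cc([C@H]4Oc5c(OC)cc(CCCO[Si](C)(C)C(C)(C)C)cc5C(=O)C4)cc3[C@H]2CO[Si](C)(C)C(C)(C)C)ccc1OCc1ccccc1
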